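**Assumption:** the target (terrequinone A) has no stereocentre and its SMILES carries no stereodescriptor, so no stereocontrol is needed; the stereocentres of intermediates 2, 4, 8 and 11 are racemic and are all destroyed later.

**Retrosynthetic overview**
- The prenyl group on the quinone replaces one hydroxyl of an unsymmetrical 2,5-dihydroxy-3,6-bis(indolyl)benzoquinone by reduction, C-prenylation and loss of water, as in the biosynthesis.
- The quinone ring is disconnected into two different indol-3-ylpyruvate methyl esters joined head-to-tail by a crossed Claisen then Dieckmann condensation, the laboratory counterpart of the enzymatic indolepyruvate dimerisation.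
- The plain ester comes from indole-3-pyruvic acid; the 2-(1,1-dimethylallyl) ester comes from methyl indole-3-acetate by C2 reverse prenylation, oxalylation and dealkoxycarbonylation.
- Ring order: both indole rings are bought; the quinone ring is the only ring formed (step 5), and the last step only modifies it.

**Step 1**
Reactants: 1 methyl 2-(1H-indol-3-yl)acetate
Product: 3 methyl 2-[2-(2-methylbut-3-en-2-yl)-1H-indol-3-yl]acetate, via chloroindolenine 2 (not isolated)
Conditions: tBuOCl, Et3N, THF, −78 °C; then B-prenyl-9-BBN (premade from 9-BBN dimer + 3-methylbuta-1,2-diene, THF, rt), −78 °C to rt; aq. NaHCO3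
Reagents that add atoms: 3-methylbuta-1,2-diene, CC(C)=C=C (delivered as B-prenyl-9-BBN, CC(C)=CCB1C2CCCC1CCC2); tert-butyl hypochlorite, CC(C)(C)OCl (its chlorine is in 2 only)
Why: C3-chlorination gives the 3-chloroindolenine, whose C=N carbon is allylated by the allylborane through a six-membered transition state with allylic transposition (reverse prenylation of a 3-substituted indole via allylboration of a chloroindolenine), and loss of HCl restores the indole; the ester is inert to the borane at low temperature and no stereocentre remains.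

**Step 2**
Reactants: 3 methyl 2-[2-(2-methylbut-3-en-2-yl)-1H-indol-3-yl]acetate
Product: 4 dimethyl 2-[2-(2-methylbut-3-en-2-yl)-1H-indol-3-yl]-3-oxobutanedioate
Conditions: (CO2Me)2, NaOMe, THF–MeOH, 0 to 50 °C; then cold 1 M HCl
Reagents that add atoms: dimethyl oxalate, COC(=O)C(=O)OC
Why: Crossed Claisen condensation of an arylacetate with non-enolisable dimethyl oxalate, driven by formation of the stabilised enolate of the product; the new CH centre is enolised and racemic and is lost in step 3.

**Step 3**
Reactants: 4 dimethyl 2-[2-(2-methylbut-3-en-2-yl)-1H-indol-3-yl]-3-oxobutanedioate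
Product: 5 methyl 3-[2-(2-methylbut-3-en-2-yl)-1H-indol-3-yl]-2-oxopropanoate
Conditions: LiCl, H2O (2 equiv), DMSO, 120 °C
Reagents that add atoms: none
Why: Krapcho dealkoxycarbonylation removes only the ester that is β to the ketone, because only that carboxylate can decarboxylate, and the neutral conditions spare the acid-sensitive 1,1-dimethylallyl indole and the α-keto ester.

**Step 4**
Reactants: 6 3-(1H-indol-3-yl)-2-oxopropanoic acid (indole-3-pyruvic acid)
Product: 7 methyl 3-(1H-indol-3-yl)-2-oxopropanoate
Conditions: MeI, KHCO3, DMF, rt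
Reagents that add atoms: iodomethane, CI
Why: SN2 O-alkylation of the carboxylate; bicarbonate ionises the carboxylic acid but not the enol or the indole N–H, so only the ester forms.

**Step 5**
Reactants: 5 methyl 3-[2-(2-methylbut-3-en-2-yl)-1H-indol-3-yl]-2-oxopropanoate; 7 methyl 3-(1H-indol-3-yl)-2-oxopropanoate
Product: 9 2,5-dihydroxy-3-(1H-indol-3-yl)-6-[2-(2-methylbut-3-en-2-yl)-1H-indol-3-yl]cyclohexa-2,5-diene-1,4-dione, via triketo ester 8 (not isolated)
Conditions: NaOMe (4.5 equiv), 7 (3 equiv), MeOH–toluene, 80 °C, 5 added over 4 h, MeOH distilled off; then 1 M HCl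
Reagents that add atoms: none
Why: Proposed new method: under reversible alkoxide conditions the unhindered enolate carbon of 7 acylates the ester carbon of 5 (Claisen) to give 8, whose indolylmethylene carbon then closes onto the remaining ester (Dieckmann), and the resulting tetraketone tautomerises to the dihydroxyquinone dianion, a thermodynamic sink that drains the reversible aldol dimers; excess 7 and slow addition of 5 bias the statistical outcome toward the crossed product, and self-condensation of 5 is retarded by its 2-tert-alkyl group; the closest known reaction type is the head-to-tail Claisen–Dieckmann dimerisation of α-keto esters generated from simple esters and dialkyl oxalates, which gives 3,6-dialkyl-2,5-dihydroxybenzoquinones.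

**Step 6**
Reactants: 9 2,5-dihydroxy-3-(1H-indol-3-yl)-6-[2-(2-methylbut-3-en-2-yl)-1H-indol-3-yl]cyclohexa-2,5-diene-1,4-dione
Product: 12 2-hydroxy-6-(1H-indol-3-yl)-3-[2-(2-methylbut-3-en-2-yl)-1H-indol-3-yl]-5-(3-methylbut-2-en-1-yl)cyclohexa-2,5-diene-1,4-dione (terrequinone A), via leuco tetrol 10 (not isolated), via prenyl ketol 11 (not isolated)
Conditions: Na2S2O4, EtOAc/H2O, Ar, rt, organic phase dried and concentrated under Ar; then Pd(PPh3)4 (5 mol %), prenyl acetate (1.1 equiv), THF, 50 °C; then TsOH·H2O (cat.), air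
Reagents that add atoms: 3-methylbut-2-en-1-yl acetate (prenyl acetate), CC(=O)OCC=C(C)C
Why: Proposed new method: dithionite gives tetrol 10, an aromatic bis-enediol, and Tsuji–Trost allylation with zerovalent palladium (O-allylation reversible, attack at the unsubstituted allyl terminus) should deliver the prenyl group to a hydroxyl-bearing carbon next to the unhindered indol-3-yl group rather than next to the 2-tert-alkylindolyl group (the two such carbons are equivalent), giving ketol 11, which loses water by vinylogous β-elimination directly to the quinone 12; the closest known reaction type is palladium-catalysed C-allylation of ascorbic acid and of 2-hydroxy-1,4-naphthoquinone, and the racemic centre of 11 disappears on dehydration.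

**Compound list**
1 | methyl 2-(1H-indol-3-yl)acetate | COC(=O)Cc1c[nH]c2ccccc12 | starting material
2 | methyl 2-(3-chloro-3H-indol-3-yl)acetate (racemic, not isolated) | COC(=O)CC1(Cl)C=Nc2ccccc12 | intermediate
3 | methyl 2-[2-(2-methylbut-3-en-2-yl)-1H-indol-3-yl]acetate | COC(=O)Cc1c(C(C)(C)C=C)[nH]c2ccccc12 | intermediate
4 | dimethyl 2-[2-(2-methylbut-3-en-2-yl)-1H-indol-3-yl]-3-oxobutanedioate (racemic, largely enol) | COC(=O)C(=O)C(C(=O)OC)c1c(C(C)(C)C=C)[nH]c2ccccc12 | intermediate
5 | methyl 3-[2-(2-methylbut-3-en-2-yl)-1H-indol-3-yl]-2-oxopropanoate | COC(=O)C(=O)Cc1c(C(C)(C)C=C)[nH]c2ccccc12 | intermediate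
6 | 3-(1H-indol-3-yl)-2-oxopropanoic acid | OC(=O)C(=O)Cc1c[nH]c2ccccc12 | starting material
7 | methyl 3-(1H-indol-3-yl)-2-oxopropanoate | COC(=O)C(=O)Cc1c[nH]c2ccccc12 | intermediate
8 | methyl 3-(1H-indol-3-yl)-6-[2-(2-methylbut-3-en-2-yl)-1H-indol-3-yl]-2,4,5-trioxohexanoate (racemic, not isolated) | COC(=O)C(=O)C(c1c[nH]c2ccccc12)C(=O)C(=O)Cc1c(C(C)(C)C=C)[nH]c2ccccc12 | intermediate
9 | 2,5-dihydroxy-3-(1H-indol-3-yl)-6-[2-(2-methylbut-3-en-2-yl)-1H-indol-3-yl]cyclohexa-2,5-diene-1,4-dione | O=C1C(O)=C(c2c[nH]c3ccccc23)C(=O)C(O)=C1c1c(C(C)(C)C=C)[nH]c2ccccc12 | intermediate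
10 | 3-(1H-indol-3-yl)-6-[2-(2-methylbut-3-en-2-yl)-1H-indol-3-yl]benzene-1,2,4,5-tetrol (not isolated) | Oc1c(O)c(-c2c[nH]c3ccccc23)c(O)c(O)c1-c1c(C(C)(C)C=C)[nH]c2ccccc12 | intermediate
11 | 3,4,6-trihydroxy-5-(1H-indol-3-yl)-2-[2-(2-methylbut-3-en-2-yl)-1H-indol-3-yl]-6-(3-methylbut-2-en-1-yl)cyclohexa-2,4-dien-1-one (racemic, not isolated) | O=C1C(c2c(C(C)(C)C=C)[nH]c3ccccc23)=C(O)C(O)=C(c2c[nH]c3ccccc23)C1(O)CC=C(C)C | intermediate
12 | 2-hydroxy-6-(1H-indol-3-yl)-3-[2-(2-methylbut-3-en-2-yl)-1H-indol-3-yl]-5-(3-methylbut-2-en-1-yl)cyclohexa-2,5-diene-1,4-dione (terrequinone A, achiral) | C=CC(C)(C)c1[nH]c2ccccc2c1C1=C(O)C(=O)C(c2c[nH]c3ccccc23)=C(CC=C(C)C)C1=O | target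

**Step count and risks**
Total steps: 6. Longest linear sequence: 5 (steps 1, 2, 3, 5, 6). Steps 5 and 6 are untested proposals.

Most likely to fail, in order:

1. **Step 5 (crossed Claisen–Dieckmann).** The risks are aldol-type dimers instead of Claisen products and statistical scrambling; the symmetrical dimer of 7, 2,5-dihydroxy-3,6-di(1H-indol-3-yl)benzoquinone, is the expected main by-product and must be separated by chromatography. Fallback: a directed, kinetically controlled sequence that sets out from 5 and returns at 9. Ester 5 is hydrolysed (LiOH, THF/H2O, 0 °C) to 3-[2-(2-methylbut-3-en-2-yl)-1H-indol-3-yl]-2-oxopropanoic acid F1. This is coupled with thiophenol (EDC·HCl, cat. DMAP, CH2Cl2) to S-phenyl 3-[2-(2-methylbut-3-en-2-yl)-1H-indol-3-yl]-2-oxopropanethioate F2. Soft enolisation of 7 (MgBr2·OEt2, iPr2NEt, CH2Cl2) then lets its magnesium enolate attack only the more electrophilic thioester of F2, giving 8 as a discrete compound. A separate Dieckmann closure of 8 (NaOMe, MeOH, then HCl) rejoins the route at 9.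

2. **Step 6 (reductive C-prenylation).** The risks are O- versus C-allylation, attack next to the wrong indole or at an aryl-bearing carbon, and redox exchange between 10 and product quinone that regenerates 9 (recoverable and recyclable). Fallback: a cross-coupling approach that sets out from 9 and returns at 12. The less hindered hydroxyl, next to the plain indole, is converted with (COCl)2 (1.0 equiv) and cat. DMF in CH2Cl2 at 0 °C into 2-chloro-5-hydroxy-3-(1H-indol-3-yl)-6-[2-(2-methylbut-3-en-2-yl)-1H-indol-3-yl]cyclohexa-2,5-diene-1,4-dione F3. Stille coupling of this vinylogous acid chloride with tributyl(3-methylbut-2-en-1-yl)stannane (Pd(PPh3)4, DMF, 60 °C) gives 12.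

3. **Step 3 (Krapcho dealkoxycarbonylation).** The risks are competing cleavage of the α-keto ester and thermal loss of CO from the oxalyl unit. Fallback: a different access to 5 that sets out from 7, returns at 5 and bypasses steps 1 to 3. Keto ester 7 is protected (HC(OMe)3, MeOH, cat. TsOH) as methyl 3-(1H-indol-3-yl)-2,2-dimethoxypropanoate F4. The step 1 reverse prenylation (tBuOCl, Et3N, then B-prenyl-9-BBN) passes through methyl 3-(3-chloro-3H-indol-3-yl)-2,2-dimethoxypropanoate F5 and gives methyl 2,2-dimethoxy-3-[2-(2-methylbut-3-en-2-yl)-1H-indol-3-yl]propanoate F6. Mild hydrolysis of the ketal (aq. TFA, THF, 0 °C to rt) releases 5.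

**Further compounds**
F1 | step 5 | 3-[2-(2-methylbut-3-en-2-yl)-1H-indol-3-yl]-2-oxopropanoic acid | OC(=O)C(=O)Cc1c(C(C)(C)C=C)[nH]c2ccccc12
F2 | step 5 | S-phenyl 3-[2-(2-methylbut-3-en-2-yl)-1H-indol-3-yl]-2-oxopropanethioate | O=C(Sc1ccccc1)C(=O)Cc1c(C(C)(C)C=C)[nH]c2ccccc12
F3 | step 6 | 2-chloro-5-hydroxy-3-(1H-indol-3-yl)-6-[2-(2-methylbut-3-en-2-yl)-1H-indol-3-yl]cyclohexa-2,5-diene-1,4-dione | O=C1C(Cl)=C(c2c[nH]c3ccccc23)C(=O)C(O)=C1c1c(C(C)(C)C=C)[nH]c2ccccc12
F4 | step 3 | methyl 3-(1H-indol-3-yl)-2,2-dimethoxypropanoate | COC(=O)C(OC)(OC)Cc1c[nH]c2ccccc12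
F5 | step 3 | methyl 3-(3-chloro-3H-indol-3-yl)-2,2-dimethoxypropanoate (racemic, not isolated) | COC(=O)C(OC)(OC)CC1(Cl)C=Nc2ccccc12
F6 | step 3 | methyl 2,2-dimethoxy-3-[2-(2-methylbut-3-en-2-yl)-1H-indol-3-yl]propanoate | COC(=O)C(OC)(OC)Cc1c(C(C)(C)C=C)[nH]c2ccccc12
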